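**Assumption:** a recombinant aromatic prenyltransferase with genistein C6-dimethylallyltransferase activity is taken as an obtainable catalyst, and DMAPP triammonium salt as a commercial reagent. Side-chain atoms are numbered C1'' (CH2 on C6), C2'' (carbinol), C3'' (alkene carbon bearing CH3), C4'' (=CH2). The target stereocentre C2'' is (R).

## Retrosynthetic overview

1. The target is commercial genistein (rings A, C and B intact) plus one oxidised prenyl unit on C6 of ring A, the carbon between 5-OH and 7-OH. No ring has to be formed.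
2. Key disconnection: the C6–C1'' bond, made on unprotected genistein by an aromatic prenyltransferase with DMAPP, copying the biosynthetic prenylation. C6 must be chosen over C8, C3' and three phenol oxygens, which no small reagent does without a protection and relay sequence.
3. The C2''(R)-OH / C3''=C4'' exo-methylene pattern is read as an isomerised 2'',3''-prenyl epoxide. C2'' is set by catalyst-controlled epoxidation of the C2''=C3'' alkene.
4. The epoxide is opened to the allylic alcohol by syn-elimination that cleaves C3''–O and leaves C2''–O untouched. Three O-allyl ethers mask the phenols in between and leave under Pd(0) without acid.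

Key step: step 1

## Route

Step 1
Reactants: 1 genistein; 2 dimethylallyl diphosphate (DMAPP) triammonium salt
Product: 3 wighteone (6-prenylgenistein)
Conditions: recombinant genistein 6-C-dimethylallyltransferase (aromatic prenyltransferase; plant UbiA-type as yeast microsomes or soluble fungal DMATS-type), MgCl2, Tris-HCl pH 7.5–9, 5% DMSO, 30 °C; EtOAc extraction
Reagents that add atoms: none
Why: The enzyme ionises Mg-bound DMAPP to a dimethylallyl cation–diphosphate pair held over ring A, C6 attacks C1 of the cation in an enzymatic Friedel–Crafts alkylation, and loss of H6 restores the arene. The closest known reaction type is the C6-dimethylallylation of genistein and related 5,7-dihydroxy(iso)flavonoids by plant membrane-bound and fungal soluble aromatic prenyltransferases. No ring is closed and no stereocentre is formed. The step needs C6 over C8, C3' and the three phenol oxygens, and regular (C1) over reverse (C3) attachment of the C5 unit; the substrate does not secure this, since C6 and C8 are electronically alike, so it rests on the orientation of the isoflavone in the active site. The precursor is unprotected commercial genistein, so this one step should replace the protection, O-allylation, Claisen and metathesis sequence of a chemical C6-prenylation.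

Step 2
Reactants: 3 wighteone
Product: 4 5,7-bis(allyloxy)-3-[4-(allyloxy)phenyl]-6-(3-methylbut-2-en-1-yl)-4H-chromen-4-one
Conditions: allyl bromide (6 equiv), K2CO3 (6 equiv), DMF, 60 °C
Reagents that add atoms: allyl bromide, C=CCBr
Why: Williamson O-alkylation should cap all three phenols (the chelated, flanked 5-OH needs the excess and warming) so that no ortho-phenol can open the later epoxide; allyl survives epoxidation and aluminium amide and is removed without acid.

Step 3
Reactants: 4 tri-O-allyl wighteone
Product: 5 5,7-bis(allyloxy)-3-[4-(allyloxy)phenyl]-6-{[(2R)-3,3-dimethyloxiran-2-yl]methyl}-4H-chromen-4-one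
Conditions: D-fructose-derived ketone catalyst (30 mol%), Oxone, K2CO3, Bu4NHSO4 (cat.), MeCN–dimethoxymethane / aq. borate–EDTA buffer (pH ca. 10.5), 0 °C
Reagents that add atoms: potassium peroxymonosulfate (active component of Oxone), [K+].[O-]S(=O)(=O)OO
Why: Shi asymmetric epoxidation: the chiral dioxirane delivers oxygen through a spiro transition state to one face of the electron-rich trisubstituted C2''=C3'' alkene, which should give the (2''R)-epoxide by catalyst control, while the monosubstituted allyl ether alkenes and the electron-poor C2=C3 bond of the chromone should react far more slowly.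

Step 4
Reactants: 5 (R)-epoxide
Product: 7 5,7-bis(allyloxy)-3-[4-(allyloxy)phenyl]-6-[(2R)-2-hydroxy-3-methylbut-3-en-1-yl]-4H-chromen-4-one, via diethylaluminium C2''-alkoxide 6 (not isolated)
Conditions: Et2Al–TMP (4 equiv; from TMP-H, n-BuLi, Et2AlCl), toluene, 0 °C to rt; aq. Rochelle salt
Reagents that add atoms: none
Why: Epoxide to allylic alcohol isomerisation with a bulky aluminium amide: aluminium binds the epoxide oxygen and the amide removes a proton from a C3'' methyl group in a syn-elimination that cleaves C3''–O, so the C2''–O bond and its (R) configuration are not touched and the C3''=C4'' exo-methylene is formed.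

Step 5
Reactants: 7 tri-O-allyl allylic alcohol
Product: 8 5,7-dihydroxy-3-(4-hydroxyphenyl)-6-[(2R)-2-hydroxy-3-methylbut-3-en-1-yl]-4H-chromen-4-one (target)
Conditions: Pd(PPh3)4 (5 mol%), K2CO3, MeOH–THF (degassed), rt; then aq. NH4Cl
Reagents that add atoms: none
Why: Pd(0)-catalysed deallylation of the Tsuji–Trost type: oxidative addition into the three aryl allyl ethers releases the phenoxides and methanol traps the π-allyl units, while the free secondary allylic alcohol should not be ionised under these basic conditions, so C2'' is retained.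

## Compound list

1 | genistein, 5,7-dihydroxy-3-(4-hydroxyphenyl)-4H-chromen-4-one | O=c1c(-c2ccc(O)cc2)coc2cc(O)cc(O)c12 | starting material
2 | dimethylallyl diphosphate (3-methylbut-2-en-1-yl diphosphate), triammonium salt | CC(C)=CCOP(=O)([O-])OP(=O)([O-])[O-].[NH4+].[NH4+].[NH4+] | starting material
3 | wighteone, 5,7-dihydroxy-3-(4-hydroxyphenyl)-6-(3-methylbut-2-en-1-yl)-4H-chromen-4-one | CC(C)=CCc1c(O)cc2occ(-c3ccc(O)cc3)c(=O)c2c1O | intermediate
4 | 5,7-bis(allyloxy)-3-[4-(allyloxy)phenyl]-6-(3-methylbut-2-en-1-yl)-4H-chromen-4-one | CC(C)=CCc1c(OCC=C)cc2occ(-c3ccc(OCC=C)cc3)c(=O)c2c1OCC=C | intermediate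
5 | 5,7-bis(allyloxy)-3-[4-(allyloxy)phenyl]-6-{[(2R)-3,3-dimethyloxiran-2-yl]methyl}-4H-chromen-4-one | CC1(C)O[C@@H]1Cc1c(OCC=C)cc2occ(-c3ccc(OCC=C)cc3)c(=O)c2c1OCC=C | intermediate
6 | diethylaluminium (2R)-1-{5,7-bis(allyloxy)-3-[4-(allyloxy)phenyl]-4-oxo-4H-chromen-6-yl}-3-methylbut-3-en-2-olate | C=C(C)[C@H](O[Al](CC)CC)Cc1c(OCC=C)cc2occ(-c3ccc(OCC=C)cc3)c(=O)c2c1OCC=C | intermediate (not isolated)
7 | 5,7-bis(allyloxy)-3-[4-(allyloxy)phenyl]-6-[(2R)-2-hydroxy-3-methylbut-3-en-1-yl]-4H-chromen-4-one | C=C(C)[C@H](O)Cc1c(OCC=C)cc2occ(-c3ccc(OCC=C)cc3)c(=O)c2c1OCC=C | intermediate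
8 | 5,7-dihydroxy-3-(4-hydroxyphenyl)-6-[(2R)-2-hydroxy-3-methylbut-3-en-1-yl]-4H-chromen-4-one | C=C(C)[C@H](O)Cc1c(O)cc2occ(-c3ccc(O)cc3)c(=O)c2c1O | target

## Step count and risks

Total steps: 5. Longest linear sequence: 5 steps (1 to 8).

**Step 1 (most likely to fail).** The enzymatic prenylation may stall at low conversion (poor solubility of genistein in buffer, hydrolysis of DMAPP, product inhibition), or the chosen enzyme may leak the prenyl group to C8, C3' or oxygen. The fallback sets out from 1 and comes back at 3, and makes the C6–C1'' bond by a chelation-directed sigmatropic relay.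
- MOMCl and iPr2NEt in CH2Cl2 should protect the two unchelated phenols to give 5-hydroxy-7-(methoxymethoxy)-3-[4-(methoxymethoxy)phenyl]-4H-chromen-4-one F1.
- Allyl bromide and K2CO3 in DMF should give 5-(allyloxy)-7-(methoxymethoxy)-3-[4-(methoxymethoxy)phenyl]-4H-chromen-4-one F2.
- Eu(fod)3-catalysed ortho-Claisen rearrangement (CHCl3, 60 °C), for which C6 is the only ortho position of O5, should give 6-allyl-5-hydroxy-7-(methoxymethoxy)-3-[4-(methoxymethoxy)phenyl]-4H-chromen-4-one F3.
- Cross-metathesis with 2-methyl-2-butene (second-generation Ru–NHC benzylidene catalyst, CH2Cl2, 40 °C) should give 5-hydroxy-7-(methoxymethoxy)-3-[4-(methoxymethoxy)phenyl]-6-(3-methylbut-2-en-1-yl)-4H-chromen-4-one F4.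
- Brief treatment with dilute HCl in MeOH should remove both MOM groups and return wighteone 3.

**Step 4.** The aluminium amide may instead abstract a benzylic C1'' proton (giving the styrenyl tertiary alcohol), or may be consumed by chelation to or attack on the chromone and the 5-O-allyl ether. The fallback sets out from 5 and comes back at 7, and replaces base-mediated elimination by hydrolysis and dehydration.
- Acid-catalysed hydrolysis (cat. HClO4, THF–H2O, 0 °C) should open the epoxide at the tertiary C3'' with C2'' untouched, giving 5,7-bis(allyloxy)-3-[4-(allyloxy)phenyl]-6-[(2R)-2,3-dihydroxy-3-methylbutyl]-4H-chromen-4-one F5.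
- Ac2O and pyridine should acylate only the secondary hydroxyl, giving (2R)-1-{5,7-bis(allyloxy)-3-[4-(allyloxy)phenyl]-4-oxo-4H-chromen-6-yl}-3-hydroxy-3-methylbutan-2-yl acetate F6.
- SOCl2 and pyridine at 0 °C should dehydrate the tertiary alcohol towards a methyl group, giving (2R)-1-{5,7-bis(allyloxy)-3-[4-(allyloxy)phenyl]-4-oxo-4H-chromen-6-yl}-3-methylbut-3-en-2-yl acetate F7.
- K2CO3 in MeOH should cleave the acetate to give 7.

**Step 3.** Facial selectivity may be eroded by the bulky di-ortho-alkoxybenzyl substituent, or the oxidant may also attack the allyl ethers or the C2=C3 bond. The fallback sets out from 4 and comes back at 7; it is stereoconvergent and avoids the epoxide.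
- Schenck ene photooxygenation (O2, tetraphenylporphyrin, hν, CH2Cl2, 0 °C) should give the racemic secondary allylic hydroperoxide 5,7-bis(allyloxy)-3-[4-(allyloxy)phenyl]-6-(2-hydroperoxy-3-methylbut-3-en-1-yl)-4H-chromen-4-one F8. The regioisomeric tertiary hydroperoxide cannot dehydrate and would be separated.
- Ac2O, pyridine and DMAP in the same flask should dehydrate F8 to the enone 5,7-bis(allyloxy)-3-[4-(allyloxy)phenyl]-6-(3-methyl-2-oxobut-3-en-1-yl)-4H-chromen-4-one F9.
- Corey–Bakshi–Shibata reduction ((S)-methyl oxazaborolidine, catecholborane, toluene, −78 °C), with the isopropenyl group as the large substituent, should funnel both enantiomeric series into (R)-7. The sense of induction would have to be confirmed.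

## Further compounds

F1 | step 1 | 5-hydroxy-7-(methoxymethoxy)-3-[4-(methoxymethoxy)phenyl]-4H-chromen-4-one | COCOc1ccc(-c2coc3cc(OCOC)cc(O)c3c2=O)cc1
F2 | step 1 | 5-(allyloxy)-7-(methoxymethoxy)-3-[4-(methoxymethoxy)phenyl]-4H-chromen-4-one | COCOc1ccc(-c2coc3cc(OCOC)cc(OCC=C)c3c2=O)cc1
F3 | step 1 | 6-allyl-5-hydroxy-7-(methoxymethoxy)-3-[4-(methoxymethoxy)phenyl]-4H-chromen-4-one | C=CCc1c(OCOC)cc2occ(-c3ccc(OCOC)cc3)c(=O)c2c1O
F4 | step 1 | 5-hydroxy-7-(methoxymethoxy)-3-[4-(methoxymethoxy)phenyl]-6-(3-methylbut-2-en-1-yl)-4H-chromen-4-one | CC(C)=CCc1c(OCOC)cc2occ(-c3ccc(OCOC)cc3)c(=O)c2c1O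
F5 | step 4 | 5,7-bis(allyloxy)-3-[4-(allyloxy)phenyl]-6-[(2R)-2,3-dihydroxy-3-methylbutyl]-4H-chromen-4-one | CC(C)(O)[C@H](O)Cc1c(OCC=C)cc2occ(-c3ccc(OCC=C)cc3)c(=O)c2c1OCC=C
F6 | step 4 | (2R)-1-{5,7-bis(allyloxy)-3-[4-(allyloxy)phenyl]-4-oxo-4H-chromen-6-yl}-3-hydroxy-3-methylbutan-2-yl acetate | CC(C)(O)[C@H](OC(C)=O)Cc1c(OCC=C)cc2occ(-c3ccc(OCC=C)cc3)c(=O)c2c1OCC=C
F7 | step 4 | (2R)-1-{5,7-bis(allyloxy)-3-[4-(allyloxy)phenyl]-4-oxo-4H-chromen-6-yl}-3-methylbut-3-en-2-yl acetate | C=C(C)[C@H](OC(C)=O)Cc1c(OCC=C)cc2occ(-c3ccc(OCC=C)cc3)c(=O)c2c1OCC=C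
F8 | step 3 | 5,7-bis(allyloxy)-3-[4-(allyloxy)phenyl]-6-(2-hydroperoxy-3-methylbut-3-en-1-yl)-4H-chromen-4-one (racemic) | C=C(C)C(OO)Cc1c(OCC=C)cc2occ(-c3ccc(OCC=C)cc3)c(=O)c2c1OCC=C
F9 | step 3 | 5,7-bis(allyloxy)-3-[4-(allyloxy)phenyl]-6-(3-methyl-2-oxobut-3-en-1-yl)-4H-chromen-4-one | C=C(C)C(=O)Cc1c(OCC=C)cc2occ(-c3ccc(OCC=C)cc3)c(=O)c2c1OCC=C
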